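- I decide to book the flat end of the south-east run as a balance and to watch c(first product) as well as the target.

common to all: starting material 0.020 M; free enzyme 0.01 mol%

| run | second substrate | temperature | remark | time |
|---|---|---|---|---|
| south-east | 5 equiv | 25 °C | the very flask that is asked about, followed so far |  |
| north-west | 5 equiv | 31 °C | run made earlier |  |
| flask | 5.00 equiv | 25 °C |  | 8.0 d |

| run | time / d | target / % |
|---|---|---|
| south-east | 0.625 | 24 |
| south-east | 1.67 | 34 |
| south-east | 3.00 | 38 |
| south-east | 8.00 | 39 |
| north-west | 0.625 | 26 |
| north-west | 1.67 | 28 |
| north-west | 3.00 | 34 |
| north-west | 8.00 | 31 |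

(each reading ± 2 percentage points)

- green: at 8.0 d add second substrate, 50.0% of the amount charged, then wait 2.5 d
- amber: at 8.0 d take out 90% of the first product then present, then wait 2.5 d
- blue: at 8.0 d raise the temperature by 10 K, then wait 2.5 d
- red: at 8.0 d add free enzyme, 50.0% of the amount charged, then wait 2.5 d
- teal: change nothing and wait 2.5 d more

- additions leave the volume as it is

* target, in percent of the starting material first charged, at 8.0 d
* what to do for the largest gain in target; "none" if nothing gains more than 2 percentage points (green / amber / blue / red / teal / none)
* target present, in percent of the starting material first charged, after red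
* target present, in percent of the starting material first charged, after teal

- I take my ground from the two runs. The south-east target holds at 38% and 39% within the scatter, and the warmer north-west run ends lower, at 31%, as a balance that gives way on heating can.
- The ledger opens with the starting material, the limiting reagent: 0.020 M against 5 equiv of second substrate.
- First entry: 39% of it stands as target at 8.00 d, and I book one first product with each target, so c(first product) is 0.00780 M.
- Second entry: the enzyme, at 0.01 mol%, can hold no more than that share, so I pass over its bound forms.
- Closing entry: 61.0% remains as starting material, and c(second substrate) is 0.0922 M.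
- The quantity I carry is the balance quotient Q, which is c(target) times c(first product) over c(starting material) times c(second substrate). As a reading, with the scatter of the target under it, the ledger makes it 0.0541.
- I hold Q fixed at 25 °C and rebook the options that keep that temperature. Blue leaves that temperature, so Q does not carry over to it: as a reading, the ledger of the warmer north-west run makes Q 0.0297 at 31 °C, which speaks against heating. Amber gains 16 percentage points, and green gains less, 6.5 points.
- A catalyst moves no balance, so I leave the target at 39% now, after red and after teal, and I choose amber.
- The forecast differs: 39% now, 39% after teal, but red as the best option with 50% after it, on the ground that “the plateau is a limit on catalyst lifetime”.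
- The simulation gives 38.7% now, 38.7% after red and 38.7% after teal. Its best option is amber, with gains of 15 points for amber, 6.2 points for green, −11 points for blue, 0 points for red and 0 points for teal.

    free enzyme → unfolded enzyme (k = 2.76 × 10⁻⁵ min⁻¹, Ea = 251 kJ mol⁻¹)
    starting material + free enzyme ⇌ first complex (K = 84.0 M⁻¹, k = 15200 M⁻¹ min⁻¹, Ea = 44.0 kJ mol⁻¹, ΔH = −7.00 kJ mol⁻¹)
    first complex ⇌ loaded enzyme + first product (K = 0.0228 M, k = 10.4 min⁻¹, Ea = 71.0 kJ mol⁻¹, ΔH = −41.0 kJ mol⁻¹)
    second substrate + loaded enzyme ⇌ second complex (K = 2.26 M⁻¹, k = 18200 M⁻¹ min⁻¹, Ea = 37.0 kJ mol⁻¹, ΔH = −47.0 kJ mol⁻¹)
    second complex ⇌ free enzyme + target (K = 0.0122 M, k = 36.2 min⁻¹, Ea = 82.0 kJ mol⁻¹, ΔH = 31.0 kJ mol⁻¹)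
    (constants at 25 °C)

- Red parts the forecast from the flask, which stays at 38.7% against the forecast's 50%, while unfolded enzyme stands at 5.47% of the catalyst charged at 8.00 d; that path makes no difference to the target at that time. Q gave amber 16 points, and the flask gave 15 points. The neighbouring flask takes 12.0 equiv of second substrate, its other charges as in the recipe, and the same Q books its target at 53.6%. That flask stands at 53.2%, with c(first product) 0.0106 M at 8.00 d.

(The data are calculated with made-up constants; the scatter is artificial.)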